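The six-membered carbocycle (C4a–C5–C6–C7–C8–C8a of the 1H-isochromene) is an enone whose tetrasubstituted C4a=C8a bond carries both arms of the pyran ring, while C6–O and C7–Me sit opposite to it. It is cut at C8–C8a and C4a–C5: a nickel-catalysed [4+2] annulation inserts the alkyne of a 1,3-enyne into the C(O)–CH2 bond of a cyclobutanone, expanding the four-membered ring by two carbons and assembling all carbons of the core at once. The precursors are an enantiopure cis-3-alkoxy-2-methylcyclobutanone and an ynenol lactone, whose enol lactone steers the regiochemistry and later releases the propanoic acid when the pyran oxygen displaces it.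

Key step: step 7

Assumption: dichloroketene is taken to add to the face of enol ether 3 remote from the aryl group (s-trans, C–H-eclipsed conformer), so that the (S)-alcohol 1 leads to the (6R,7R) series; 1, 7, 9 and 13 are treated as commercial.

Step 1
Reactants: 1 (S)-1-(2,4,6-triisopropylphenyl)ethanol
Product: 2 (S)-allyl 1-(2,4,6-triisopropylphenyl)ethyl ether
Conditions: KH, THF, 0 °C; allyl bromide, Bu4NI (cat.), rt
Reagents that add atoms: allyl bromide, C=CCBr
Why: Williamson ether synthesis: the potassium alkoxide of the hindered benzylic alcohol should displace bromide from the unhindered allylic halide, and the carbinol stereocentre is not involved.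

Step 2
Reactants: 2 (S)-allyl 1-(2,4,6-triisopropylphenyl)ethyl ether
Product: 3 (S)-(Z)-prop-1-enyl 1-(2,4,6-triisopropylphenyl)ethyl ether
Conditions: KOtBu (cat.), DMSO, 60 °C
Reagents that add atoms: none
Why: Base-catalysed allyl-to-propenyl ether isomerization should proceed through a potassium-bridged cisoid oxyallyl anion and so give the (Z)-enol ether, the geometry that later becomes the cis relation of oxygen and methyl.

Step 3
Reactants: 3 (S)-(Z)-prop-1-enyl 1-(2,4,6-triisopropylphenyl)ethyl ether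
Product: 5 (3S,4R)-2,2-dichloro-4-methyl-3-[(1S)-1-(2,4,6-triisopropylphenyl)ethoxy]cyclobutan-1-one (3,4-cis), via dichloroketene 4 (not isolated)
Conditions: Cl3CCOCl, Zn–Cu couple, Et2O, 0 °C to rt
Reagents that add atoms: trichloroacetyl chloride, ClC(Cl)(Cl)C(Cl)=O
Why: Ketene–alkene [2+2] cycloaddition (dichloroketene from zinc dechlorination of the acid chloride): the carbonyl carbon bonds to the nucleophilic β-carbon of the enol ether, the suprafacial addition turns (Z) into 3,4-cis, and the ketene should approach the face remote from the triisopropylphenyl group, which sets C3 as S and C4 as R.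

Step 4
Reactants: 5 (3S,4R)-2,2-dichloro-4-methyl-3-[(1S)-1-(2,4,6-triisopropylphenyl)ethoxy]cyclobutan-1-one
Product: 6 (2R,3R)-2-methyl-3-[(1S)-1-(2,4,6-triisopropylphenyl)ethoxy]cyclobutan-1-one (2,3-cis)
Conditions: Zn dust, AcOH, rt
Reagents that add atoms: none
Why: Reductive dechlorination with zinc in acetic acid goes through a zinc enolate on the chlorinated carbon that should be protonated faster than it expels the hindered β-alkoxide, and neither stereocentre is touched.

Step 5
Reactants: 7 pent-4-ynoic acid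
Product: 8 (E)-5-(iodomethylidene)oxolan-2-one
Conditions: I2, NaHCO3, MeCN, 0 °C to rt, dark
Reagents that add atoms: iodine, II
Why: Iodolactonization: anti addition of carboxylate and iodine across the alkyne in the 5-exo-dig mode should give the (E)-iodo enol lactone.

Step 6
Reactants: 8 (E)-5-(iodomethylidene)oxolan-2-one; 9 tert-butyl(diphenyl)(prop-2-yn-1-yloxy)silane
Product: 10 (E)-5-[4-(tert-butyldiphenylsilyloxy)but-2-yn-1-ylidene]oxolan-2-one
Conditions: PdCl2(PPh3)2 (cat.), CuI (cat.), Et3N, THF, rt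
Reagents that add atoms: none
Why: Sonogashira coupling of the alkenyl iodide with the terminal alkyne should proceed with retention of the alkene geometry under conditions mild enough for the enol lactone.

Step 7
Reactants: 6 (2R,3R)-2-methyl-3-[(1S)-1-(2,4,6-triisopropylphenyl)ethoxy]cyclobutan-1-one; 10 (E)-5-[4-(tert-butyldiphenylsilyloxy)but-2-yn-1-ylidene]oxolan-2-one
Product: 11 (5R,6R)-2-[(tert-butyldiphenylsilyloxy)methyl]-6-methyl-3-[(E)-(5-oxooxolan-2-ylidene)methyl]-5-[(1S)-1-(2,4,6-triisopropylphenyl)ethoxy]cyclohex-2-en-1-one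
Conditions: Ni(cod)2 (10 mol%), PCy3 (20 mol%), toluene, 80 °C
Reagents that add atoms: none
Why: Zerovalent nickel should couple the strained ketone C=O of 6 with the alkyne of 10 by oxidative cyclization to a spiro oxanickelacyclopentene, β-carbon elimination then opens the four-membered ring at its C1–C4 (methylene) bond to a seven-membered nickelacycle, and C(sp3)–C(sp2) reductive elimination delivers the cyclohexenone. The closest known reaction type is the nickel-catalysed formal [4+2] annulation of cyclobutanones (and azetidinones) with internal alkynes and 1,3-enynes. The six-membered ring is closed by reductive elimination from the nickelacycle, so no ionic or radical cyclization mode applies, and the net change is insertion of the two alkyne carbons into the C(O)–CH2 bond. No stereocentre is formed: C2 and C3 of 6 become C6 and C5 of 11 untouched, because neither lies on the cleaved bond and the neutral conditions do not enolize C2. Three selectivities are needed: the CH2OSi-bearing alkyne carbon must bond to the carbonyl carbon, which the conjugated alkene secures by holding its own alkyne carbon on nickel in an η3-type array; cleavage must occur on the methylene rather than the methyl-bearing side, which the preference for the primary, less hindered alkylnickel secures; and β-alkoxy elimination from that alkylnickel must be slower than reductive elimination, which the hindered, poorly leaving 1-arylethoxy group is expected to ensure.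

Step 8
Reactants: 11 (5R,6R)-2-[(tert-butyldiphenylsilyloxy)methyl]-6-methyl-3-[(E)-(5-oxooxolan-2-ylidene)methyl]-5-[(1S)-1-(2,4,6-triisopropylphenyl)ethoxy]cyclohex-2-en-1-one
Product: 12 (5R,6R)-2-[(tert-butyldiphenylsilyloxy)methyl]-5-hydroxy-6-methyl-3-[(E)-(5-oxooxolan-2-ylidene)methyl]cyclohex-2-en-1-one
Conditions: CF3CO2H, CH2Cl2, 0 °C
Reagents that add atoms: none
Why: Acid-mediated SN1 cleavage of the 1-arylethyl ether: the electron-rich benzylic carbon ionizes and is captured by trifluoroacetate, the ring C5–O bond is not broken so its configuration is retained, and the primary tert-butyldiphenylsilyl ether is chosen to survive this acid.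

Step 9
Reactants: 13 orsellinic acid (2,4-dihydroxy-6-methylbenzoic acid)
Product: 15 2,4-bis(tert-butyldimethylsilyloxy)-6-methylbenzoic acid, via silyl ester 14 (not isolated)
Conditions: TBSCl, imidazole, DMF, rt; then AcOH, THF/H2O, rt
Reagents that add atoms: tert-butyldimethylsilyl chloride, CC(C)(C)[Si](C)(C)Cl
Why: Exhaustive silylation followed by selective hydrolysis of the labile silyl ester should leave the two aryl silyl ethers and a free carboxylic acid.

Step 10
Reactants: 12 (5R,6R)-2-[(tert-butyldiphenylsilyloxy)methyl]-5-hydroxy-6-methyl-3-[(E)-(5-oxooxolan-2-ylidene)methyl]cyclohex-2-en-1-one; 15 2,4-bis(tert-butyldimethylsilyloxy)-6-methylbenzoic acid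
Product: 17 (1R,6R)-4-[(tert-butyldiphenylsilyloxy)methyl]-6-methyl-5-oxo-3-[(E)-(5-oxooxolan-2-ylidene)methyl]cyclohex-3-en-1-yl 2,4-bis(tert-butyldimethylsilyloxy)-6-methylbenzoate, via mixed anhydride 16 (not isolated)
Conditions: 15, (CF3CO)2O, toluene, 0 °C to rt; then 12, rt
Reagents that add atoms: none
Why: Esterification through a mixed trifluoroacetic anhydride: the 2,6-disubstituted, electron-rich aroyl group reacts via its acylium ion, which the hindered secondary alcohol can capture at oxygen with retention at the carbinol carbon, and the base-free medium avoids β-elimination of the β-hydroxy ketone.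

Step 11
Reactants: 17 (1R,6R)-4-[(tert-butyldiphenylsilyloxy)methyl]-6-methyl-5-oxo-3-[(E)-(5-oxooxolan-2-ylidene)methyl]cyclohex-3-en-1-yl 2,4-bis(tert-butyldimethylsilyloxy)-6-methylbenzoate
Product: 20 3-[(6R,7R)-6-(2,4-dihydroxy-6-methylbenzoyloxy)-7-methyl-8-oxo-5,6,7,8-tetrahydro-1H-isochromen-3-yl]propanoic acid (CNP0601844.1), via triol 18 (not isolated), via spiro adduct 19 (not isolated)
Conditions: HF·pyridine, pyridine, THF, 0 °C to rt
Reagents that add atoms: none
Why: Fluoride-mediated desilylation frees the primary alcohol, which should add 6-endo-trig to the δ-carbon of the dienone (intramolecular oxa-Michael 1,6-addition) and expel the lactone carboxylate from the spiro adduct (addition–elimination on a doubly vinylogous anhydride), closing the pyran ring and releasing the propanoic acid while C6 and C7 are untouched.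

Compound list
1 | (S)-1-(2,4,6-triisopropylphenyl)ethanol | C[C@H](O)c1c(C(C)C)cc(C(C)C)cc1C(C)C | starting material
2 | (S)-allyl 1-(2,4,6-triisopropylphenyl)ethyl ether | C=CCO[C@@H](C)c1c(C(C)C)cc(C(C)C)cc1C(C)C | intermediate
3 | (S)-(Z)-prop-1-enyl 1-(2,4,6-triisopropylphenyl)ethyl ether | C/C=C\O[C@@H](C)c1c(C(C)C)cc(C(C)C)cc1C(C)C | intermediate
4 | dichloroketene | ClC(Cl)=C=O | intermediate (not isolated)
5 | (3S,4R)-2,2-dichloro-4-methyl-3-[(1S)-1-(2,4,6-triisopropylphenyl)ethoxy]cyclobutan-1-one | O=C1C(Cl)(Cl)[C@@H](O[C@@H](C)c2c(C(C)C)cc(C(C)C)cc2C(C)C)[C@H]1C | intermediate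
6 | (2R,3R)-2-methyl-3-[(1S)-1-(2,4,6-triisopropylphenyl)ethoxy]cyclobutan-1-one | O=C1C[C@@H](O[C@@H](C)c2c(C(C)C)cc(C(C)C)cc2C(C)C)[C@H]1C | intermediate
7 | pent-4-ynoic acid | C#CCCC(=O)O | starting material
8 | (E)-5-(iodomethylidene)oxolan-2-one | O=C1CC/C(=C\I)O1 | intermediate
9 | tert-butyl(diphenyl)(prop-2-yn-1-yloxy)silane | C#CCO[Si](c1ccccc1)(c1ccccc1)C(C)(C)C | starting material
10 | (E)-5-[4-(tert-butyldiphenylsilyloxy)but-2-yn-1-ylidene]oxolan-2-one | O=C1CC/C(=C\C#CCO[Si](c2ccccc2)(c2ccccc2)C(C)(C)C)O1 | intermediate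
11 | (5R,6R)-2-[(tert-butyldiphenylsilyloxy)methyl]-6-methyl-3-[(E)-(5-oxooxolan-2-ylidene)methyl]-5-[(1S)-1-(2,4,6-triisopropylphenyl)ethoxy]cyclohex-2-en-1-one | O=C1C(CO[Si](c2ccccc2)(c2ccccc2)C(C)(C)C)=C(/C=C2\CCC(=O)O2)C[C@@H](O[C@@H](C)c2c(C(C)C)cc(C(C)C)cc2C(C)C)[C@H]1C | intermediate
12 | (5R,6R)-2-[(tert-butyldiphenylsilyloxy)methyl]-5-hydroxy-6-methyl-3-[(E)-(5-oxooxolan-2-ylidene)methyl]cyclohex-2-en-1-one | O=C1C(CO[Si](c2ccccc2)(c2ccccc2)C(C)(C)C)=C(/C=C2\CCC(=O)O2)C[C@@H](O)[C@H]1C | intermediate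
13 | orsellinic acid (2,4-dihydroxy-6-methylbenzoic acid) | Cc1cc(O)cc(O)c1C(=O)O | starting material
14 | tert-butyldimethylsilyl 2,4-bis(tert-butyldimethylsilyloxy)-6-methylbenzoate | Cc1cc(O[Si](C)(C)C(C)(C)C)cc(O[Si](C)(C)C(C)(C)C)c1C(=O)O[Si](C)(C)C(C)(C)C | intermediate (not isolated)
15 | 2,4-bis(tert-butyldimethylsilyloxy)-6-methylbenzoic acid | Cc1cc(O[Si](C)(C)C(C)(C)C)cc(O[Si](C)(C)C(C)(C)C)c1C(=O)O | intermediate
16 | 2,4-bis(tert-butyldimethylsilyloxy)-6-methylbenzoic trifluoroacetic anhydride | Cc1cc(O[Si](C)(C)C(C)(C)C)cc(O[Si](C)(C)C(C)(C)C)c1C(=O)OC(=O)C(F)(F)F | intermediate (not isolated)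
17 | (1R,6R)-4-[(tert-butyldiphenylsilyloxy)methyl]-6-methyl-5-oxo-3-[(E)-(5-oxooxolan-2-ylidene)methyl]cyclohex-3-en-1-yl 2,4-bis(tert-butyldimethylsilyloxy)-6-methylbenzoate | O=C1C(CO[Si](c2ccccc2)(c2ccccc2)C(C)(C)C)=C(/C=C2\CCC(=O)O2)C[C@@H](OC(=O)c2c(C)cc(O[Si](C)(C)C(C)(C)C)cc2O[Si](C)(C)C(C)(C)C)[C@H]1C | intermediate
18 | (1R,6R)-4-(hydroxymethyl)-6-methyl-5-oxo-3-[(E)-(5-oxooxolan-2-ylidene)methyl]cyclohex-3-en-1-yl 2,4-dihydroxy-6-methylbenzoate | O=C1C(CO)=C(/C=C2\CCC(=O)O2)C[C@@H](OC(=O)c2c(C)cc(O)cc2O)[C@H]1C | intermediate (not isolated)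
19 | (6R,7R)-8-hydroxy-7-methyl-5'-oxo-6,7-dihydro-1H,5H-spiro[isochromene-3,2'-oxolan]-6-yl 2,4-dihydroxy-6-methylbenzoate (dienol spiro adduct, spiro carbon undefined) | OC1=C2COC3(CCC(=O)O3)C=C2C[C@@H](OC(=O)c2c(C)cc(O)cc2O)[C@H]1C | intermediate (not isolated)
20 | 3-[(6R,7R)-6-(2,4-dihydroxy-6-methylbenzoyloxy)-7-methyl-8-oxo-5,6,7,8-tetrahydro-1H-isochromen-3-yl]propanoic acid | Cc1cc(O)cc(O)c1C(=O)O[C@@H]1CC2=C(COC(CCC(=O)O)=C2)C(=O)[C@@H]1C | target

Total step count: 11. Longest linear sequence: 8 steps (steps 1, 2, 3, 4, 7, 8, 10, 11).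

Steps most likely to fail

Step 7. What may go wrong: zerovalent nickel may insert into the acyl–oxygen bond of the enol lactone, or the oxygenated alkene may coordinate too weakly to steer the alkyne, so that catalyst is consumed and regiocontrol is lost. The fallback sets out from 6 and returns at 20; it keeps the annulation but uses a 1,3-diyne and makes the lactone afterwards. Copper-catalysed oxidative cross-coupling (Glaser–Hay; CuCl, TMEDA, O2, acetone) of commercial tert-butyl pent-4-ynoate with an excess of 9 should give tert-butyl 8-(tert-butyldiphenylsilyloxy)octa-4,6-diynoate F1. With Ni(cod)2/PCy3 and 6 the second alkyne now takes the nickel-bound position, and the annulation should give tert-butyl 5-[(4R,5R)-2-(tert-butyldiphenylsilyloxymethyl)-4-methyl-3-oxo-5-[(1S)-1-(2,4,6-triisopropylphenyl)ethoxy]cyclohex-1-en-1-yl]pent-4-ynoate F2. CF3CO2H in CH2Cl2 then removes the auxiliary ether and the tert-butyl ester together to give 5-[(4R,5R)-2-(tert-butyldiphenylsilyloxymethyl)-5-hydroxy-4-methyl-3-oxocyclohex-1-en-1-yl]pent-4-ynoic acid F3. AgNO3-catalysed 5-exo-dig cycloisomerization of this 4-ynoic acid closes the (Z)-enol lactone, the geometric isomer of 12, F4. This is acylated as in step 10 to the (Z)-isomer of 17, F5, and desilylated as in step 11 to the (Z)-isomer of 18, F6, which converges on spiro adduct 19 and hence on 20, the alkene geometry being lost at that point.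

Step 11. What may go wrong: the freed primary alcohol may add too slowly to the enol-lactone carbon, so that the triol accumulates and intermolecular acyl transfer from the enol lactone competes. The fallback sets out from 18 (now isolated after desilylation of 17) and returns at 20; it closes the ring by carbonyl chemistry instead of addition–elimination. Hydrolysis of the enol ester (AcOH, THF/H2O, rt) should give the keto acid (1R,6R)-3-(4-carboxy-2-oxobutyl)-4-(hydroxymethyl)-6-methyl-5-oxocyclohex-3-en-1-yl 2,4-dihydroxy-6-methylbenzoate F7. This equilibrates with the six-membered lactol 3-[(6R,7R)-6-(2,4-dihydroxy-6-methylbenzoyloxy)-3-hydroxy-7-methyl-8-oxo-3,4,5,6,7,8-hexahydro-1H-isochromen-3-yl]propanoic acid F8. Dehydration with pyridinium p-toluenesulfonate over 4 Å molecular sieves in CH2Cl2 should then give the conjugated enol ether 20.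

Step 10. What may go wrong: trifluoroacetylation of the hindered secondary alcohol may outrun capture of the acylium ion, and the acid may promote loss of water from the β-hydroxy ketone towards a phenol. The fallback sets out from 12 and 13 and returns at 18; it makes the ester under neutral conditions by trapping a photogenerated acylketene. Treatment of 13 with acetone, (CF3CO)2O and CF3CO2H should give 7-hydroxy-2,2,5-trimethyl-4H-1,3-benzodioxin-4-one F9, and silylation (TBSCl, imidazole, DMF) its ether 7-(tert-butyldimethylsilyloxy)-2,2,5-trimethyl-4H-1,3-benzodioxin-4-one F10. Irradiation of this with 12 (300 nm, CH2Cl2) expels acetone to give the quinone ketene 4-(tert-butyldimethylsilyloxy)-2-methyl-6-oxocyclohexa-2,4-dien-1-ylidene ketene F11. The alcohol captures it as (1R,6R)-4-[(tert-butyldiphenylsilyloxy)methyl]-6-methyl-5-oxo-3-[(E)-(5-oxooxolan-2-ylidene)methyl]cyclohex-3-en-1-yl 4-(tert-butyldimethylsilyloxy)-2-hydroxy-6-methylbenzoate F12. HF·pyridine as in step 11 then gives 18 and, through 19, 20.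

Further compounds
F1 | step 7 | tert-butyl 8-(tert-butyldiphenylsilyloxy)octa-4,6-diynoate | CC(C)(C)OC(=O)CCC#CC#CCO[Si](c1ccccc1)(c1ccccc1)C(C)(C)C
F2 | step 7 | tert-butyl 5-[(4R,5R)-2-(tert-butyldiphenylsilyloxymethyl)-4-methyl-3-oxo-5-[(1S)-1-(2,4,6-triisopropylphenyl)ethoxy]cyclohex-1-en-1-yl]pent-4-ynoate | O=C1C(CO[Si](c2ccccc2)(c2ccccc2)C(C)(C)C)=C(C#CCCC(=O)OC(C)(C)C)C[C@@H](O[C@@H](C)c2c(C(C)C)cc(C(C)C)cc2C(C)C)[C@H]1C
F3 | step 7 | 5-[(4R,5R)-2-(tert-butyldiphenylsilyloxymethyl)-5-hydroxy-4-methyl-3-oxocyclohex-1-en-1-yl]pent-4-ynoic acid | O=C1C(CO[Si](c2ccccc2)(c2ccccc2)C(C)(C)C)=C(C#CCCC(=O)O)C[C@@H](O)[C@H]1C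
F4 | step 7 | (5R,6R)-2-[(tert-butyldiphenylsilyloxy)methyl]-5-hydroxy-6-methyl-3-[(Z)-(5-oxooxolan-2-ylidene)methyl]cyclohex-2-en-1-one | O=C1C(CO[Si](c2ccccc2)(c2ccccc2)C(C)(C)C)=C(/C=C2/CCC(=O)O2)C[C@@H](O)[C@H]1C
F5 | step 7 | (1R,6R)-4-[(tert-butyldiphenylsilyloxy)methyl]-6-methyl-5-oxo-3-[(Z)-(5-oxooxolan-2-ylidene)methyl]cyclohex-3-en-1-yl 2,4-bis(tert-butyldimethylsilyloxy)-6-methylbenzoate | O=C1C(CO[Si](c2ccccc2)(c2ccccc2)C(C)(C)C)=C(/C=C2/CCC(=O)O2)C[C@@H](OC(=O)c2c(C)cc(O[Si](C)(C)C(C)(C)C)cc2O[Si](C)(C)C(C)(C)C)[C@H]1C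
F6 | step 7 | (1R,6R)-4-(hydroxymethyl)-6-methyl-5-oxo-3-[(Z)-(5-oxooxolan-2-ylidene)methyl]cyclohex-3-en-1-yl 2,4-dihydroxy-6-methylbenzoate | O=C1C(CO)=C(/C=C2/CCC(=O)O2)C[C@@H](OC(=O)c2c(C)cc(O)cc2O)[C@H]1C
F7 | step 11 | (1R,6R)-3-(4-carboxy-2-oxobutyl)-4-(hydroxymethyl)-6-methyl-5-oxocyclohex-3-en-1-yl 2,4-dihydroxy-6-methylbenzoate | O=C1C(CO)=C(CC(=O)CCC(=O)O)C[C@@H](OC(=O)c2c(C)cc(O)cc2O)[C@H]1C
F8 | step 11 | 3-[(6R,7R)-6-(2,4-dihydroxy-6-methylbenzoyloxy)-3-hydroxy-7-methyl-8-oxo-3,4,5,6,7,8-hexahydro-1H-isochromen-3-yl]propanoic acid | O=C1C2=C(CC(O)(CCC(=O)O)OC2)C[C@@H](OC(=O)c2c(C)cc(O)cc2O)[C@H]1C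
F9 | step 10 | 7-hydroxy-2,2,5-trimethyl-4H-1,3-benzodioxin-4-one | Cc1cc(O)cc2OC(C)(C)OC(=O)c12
F10 | step 10 | 7-(tert-butyldimethylsilyloxy)-2,2,5-trimethyl-4H-1,3-benzodioxin-4-one | Cc1cc(O[Si](C)(C)C(C)(C)C)cc2OC(C)(C)OC(=O)c12
F11 | step 10 | 4-(tert-butyldimethylsilyloxy)-2-methyl-6-oxocyclohexa-2,4-dien-1-ylidene ketene | O=C=C1C(=O)C=C(O[Si](C)(C)C(C)(C)C)C=C1C
F12 | step 10 | (1R,6R)-4-[(tert-butyldiphenylsilyloxy)methyl]-6-methyl-5-oxo-3-[(E)-(5-oxooxolan-2-ylidene)methyl]cyclohex-3-en-1-yl 4-(tert-butyldimethylsilyloxy)-2-hydroxy-6-methylbenzoate | O=C1C(CO[Si](c2ccccc2)(c2ccccc2)C(C)(C)C)=C(/C=C2\CCC(=O)O2)C[C@@H](OC(=O)c2c(C)cc(O[Si](C)(C)C(C)(C)C)cc2O)[C@H]1C
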